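The numbers in the tables were generated by integration with constants of no real substance; scatter was added.

Compare, at one moment, the rates at which the short-lived intermediate goes to target and to solvolysis product, then ask how that comparison drifts with first nucleophile and heat.

common to all: gas 27 mM (held)
- dawn: substrate 0.20 M; first nucleophile 1 M; temperature 65 °C; run made earlier
- midnight: substrate 0.30 M; first nucleophile 1 M; temperature 80 °C; run made earlier
- summer: substrate 0.40 M; first nucleophile 0.50 M; temperature 65 °C; run made earlier
- Thursday's: substrate 0.40 M; first nucleophile 1.00 M; temperature 70 °C; time 6.0 d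
- Monday's: substrate 0.40 M; first nucleophile 1.00 M; temperature 90 °C; time 6.0 d

| run | time / d | target / % | intermediate / % | solvolysis product / % | other capture product / % | substrate / % |
|---|---|---|---|---|---|---|
| dawn | 0.833 | 39.3 | 2.7 | 21.5 | 12.0 | 9.1 |
| dawn | 1.67 | 47.6 | 0 | 21.4 | 15.8 | 1.1 |
| dawn | 2.50 | 46.4 | 0 | 24.0 | 13.7 | 0 |
| dawn | 3.00 | 48.6 | 0 | 24.6 | 14.4 | 0.2 |
| dawn | 4.00 | 47.2 | 0 | 24.1 | 15.2 | 2.2 |
| dawn | 5.00 | 45.6 | 0.1 | 22.9 | 15.0 | 0 |
| midnight | 0.250 | 38.4 | 0 | 36.0 | 9.7 | 1.3 |
| midnight | 0.417 | 39.0 | 0 | 36.5 | 10.6 | 1.3 |
| midnight | 0.625 | 40.5 | 1.2 | 38.1 | 10.3 | 0 |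
| midnight | 1.04 | 40.8 | 1.8 | 38.9 | 9.4 | 0 |
| midnight | 1.67 | 40.8 | 1.1 | 36.2 | 13.4 | 0 |
| midnight | 3.00 | 40.6 | 0.5 | 38.0 | 9.5 | 0 |
| summer | 0.417 | 17.2 | 5.0 | 17.8 | 11.6 | 23.3 |
| summer | 1.25 | 27.2 | 0.9 | 29.9 | 15.7 | 1.7 |
| summer | 2.00 | 27.3 | 0.3 | 31.4 | 18.3 | 0.6 |
| summer | 3.00 | 27.2 | 0 | 29.8 | 17.6 | 0 |
| summer | 5.00 | 26.7 | 0 | 28.1 | 19.5 | 1.2 |

(readings scatter by 1 percentage point)

- the earlier runs were read with a standard deviation of 1 percentage point
- at the start none of the gas is in solution

1. which of these there is most of at the end, counted by the substrate in it, Thursday's (other capture product / target / substrate / solvolysis product / intermediate)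
2. which of these there is most of at the end, counted by the substrate in it, Monday's (other capture product / target / substrate / solvolysis product / intermediate)
3. final amount of the leader among these, as a percentage of the substrate charged, in Thursday's
4. final amount of the leader among these, as a percentage of the substrate charged, in Monday's

A model of the main step by itself, substrate to intermediate and first nucleophile plus intermediate to target, puts target at 100 per cent. Adding solvolysis gives the intermediate a second exit, which the readings suggest carries no first nucleophile, so target over solvolysis product should equal S[first nucleophile]. The plateau readings give S = 1.96 /M in the dawn run and 1.08 /M in the midnight run. The summer run, at half the dawn charge of first nucleophile, reads 1.82 /M, so the proportionality roughly holds.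

Taking ln S as straight in temperature gives 1.61 /M for Thursday's. This S, target formed per solvolysis product per unit of [first nucleophile], is the selectivity factor. The same line, extrapolated, gives 0.720 /M for Monday's. With 1.00 M charged, S[first nucleophile] is reckoned above one in Thursday's, so target should lead with a share 61.6 % of the pair. In Monday's it is reckoned below one, so solvolysis product should lead with 58.1 %.

The rest, other capture product and the material missing from the balance, is taken to shrink the pair without touching S. The pair reads 70.8 % in the dawn run and 78.5 % in the midnight run. A straight line through these gives leaders of 45.2 % for Thursday's and 48.6 % for Monday's. Both flasks carry more substrate than the dawn or midnight runs, and the summer run at that loading, which also differs in holding less first nucleophile, reads a smaller pair, so these estimates may stand high.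

The forecast gives target at 44 % for Thursday's and solvolysis product at 47 % for Monday's, on the ground that “Solvolysis therefore gains with heat”.

Thursday's ends with target at 40.4 %, and Monday's with solvolysis product at 48.4 %.

    substrate → intermediate (k = 0.00310 /min, Ea = 112 kJ/mol)
    first nucleophile + intermediate → target (k = 0.0120 /M/min, Ea = 79.0 kJ/mol)
    second nucleophile + intermediate → other capture product (k = 0.130 /M/min, Ea = 67.0 kJ/mol)
    intermediate → solvolysis product (k = 0.00720 /min, Ea = 119 kJ/mol)
    gas ⇌ second nucleophile, rate k5*(csat - [second nucleophile]) (kL = 0.100 /min)
    2 substrate → homo dimer (k = 0.00220 /M/min, Ea = 67.0 kJ/mol)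
    (constants at 70 °C)

The end amounts give S = 1.53 /M for Thursday's and 0.715 /M for Monday's, against the reckoned 1.61 /M and 0.720 /M. The lead changes hands because of the temperature: Monday's flask at Thursday's temperature holds 26.4 % solvolysis product instead of 48.4 %. The loss of intermediate to solvolysis product has the higher activation energy, 119 kJ/mol against 79.0 kJ/mol for the making of target.

The neighbour of Thursday's charged with 0.25 M of first nucleophile reckons at S[first nucleophile] = 0.403, below one. That flask ends with 15.7 % target against 43.3 % solvolysis product, a ratio of 0.363, and solvolysis product leads.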